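**Retrosynthetic overview**

- The target is reached from its tetra-MOM ether by acetal cleavage, and that from a racemic 2-aryl-2,3-dihydrobenzofuran by dehydrogenation.
- The strategy rests on C2 of the furan ring: it is the one carbon bonded to O1, to C3 and to C1' of ring B. The bonds O1–C2 and C2–C3 are therefore both cut at C2. C2 comes in as the benzylic sulfonium ylide carbon of ring B, C3 as the exocyclic CH2 of a ring A ortho-quinone methide (released from a phenolic Mannich salt), and O1 as the methide oxygen.
- Ring A salt: 2,4,6-trihydroxybenzaldehyde is 4-O-prenylated and rearranged (Claisen) with the para carbon occupied by the formyl group and the two ortho carbons equivalent; then 4,6-bis-MOM protection, reductive amination and N-methylation.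
- Ring B salt: methyl 3,5-dihydroxybenzoate is MOM-protected, 2,6-dibrominated, doubly prenylated by Suzuki coupling, reduced, brominated and S-alkylated with dimethyl sulfide.
- Ring order: both benzene rings are bought; the furan ring is the only ring formed (step 12) and is made aromatic in step 13.

Key step: step 12

Remark on stereochemistry: the target has no stereocentre and no stereogenic double bond, so the compound asked for is the achiral molecule itself. C2 of 21 is formed as a racemate and becomes sp2 in step 13.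

Remark on ring A: prenyl ethers of 3,5-dialkoxyphenols with a free para position tend to pass the allyl group on to the para carbon (Claisen, then Cope), which gives the linear prenyl isomer. The rearrangement is therefore run on an aldehyde whose para carbon is the later C3 carbon. The amine is then made from that formyl group, which also fixes the position of the CH2N group.

**Route**

Step 1
Reactants: 1 2,4,6-trihydroxybenzaldehyde; 2 prenyl bromide
Product: 3 2,6-dihydroxy-4-(3-methylbut-2-enyloxy)benzaldehyde
Conditions: 2 (1.0 equiv), K2CO3 (1.1 equiv), acetone, rt to 40 °C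
Reagents that add atoms: none
Why: Williamson ether synthesis; the 4-hydroxyl, para to the formyl group and not held in a hydrogen bond to it, is the most acidic and should be alkylated first, and a weak base in acetone favours O- over C-alkylation.

Step 2
Reactants: 3 2,6-dihydroxy-4-(3-methylbut-2-enyloxy)benzaldehyde
Product: 5 2,4,6-trihydroxy-3-(2-methylbut-3-en-2-yl)benzaldehyde, via ortho-dienone 4 (not isolated)
Conditions: PhNEt2, 180 °C, Ar, sealed tube
Reagents that add atoms: none
Why: Aromatic Claisen rearrangement ([3,3]): the dimethyl-substituted allyl terminus bonds to an ortho carbon and so turns the prenyl ether into a C-bound 1,1-dimethylallyl group; the two ortho carbons of 3 are equivalent, the para carbon carries the formyl group so that a further Cope shift has no aromatisable outlet, and enolisation of dienone 4 should give 5.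

Step 3
Reactants: 5 2,4,6-trihydroxy-3-(2-methylbut-3-en-2-yl)benzaldehyde
Product: 6 2-hydroxy-4,6-bis(methoxymethoxy)-3-(2-methylbut-3-en-2-yl)benzaldehyde
Conditions: MOMCl (2.2 equiv), i-Pr2NEt, CH2Cl2, 0 °C to rt
Reagents that add atoms: chloromethyl methyl ether (MOMCl), COCCl
Why: O-alkylation of phenols to MOM acetals under amine base; the 4-hydroxyl and the unhindered 6-hydroxyl should react, while the 2-hydroxyl, chelated to the formyl oxygen and flanked by the tert-alkyl group, is expected to stay free.

Step 4
Reactants: 6 2-hydroxy-4,6-bis(methoxymethoxy)-3-(2-methylbut-3-en-2-yl)benzaldehyde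
Product: 8 2-[(dimethylamino)methyl]-3,5-bis(methoxymethoxy)-6-(2-methylbut-3-en-2-yl)phenol, via iminium phenolate 7 (not isolated)
Conditions: Me2NH (2 M in THF), AcOH (cat.), NaBH(OAc)3, ClCH2CH2Cl, rt
Reagents that add atoms: dimethylamine, CNC
Why: Reductive amination: dimethylamine condenses with the aldehyde to iminium phenolate 7, which the mild acyloxyborohydride should reduce without touching alkenes or acetals, so the CH2N group sits unambiguously ortho to the free phenol.

Step 5
Reactants: 8 2-[(dimethylamino)methyl]-3,5-bis(methoxymethoxy)-6-(2-methylbut-3-en-2-yl)phenol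
Product: 9 [2-hydroxy-4,6-bis(methoxymethoxy)-3-(2-methylbut-3-en-2-yl)benzyl]trimethylammonium iodide
Conditions: MeI (excess), Et2O, rt, dark
Reagents that add atoms: iodomethane, CI
Why: Menshutkin N-methylation of the tertiary benzylic amine; without added base the phenol is not methylated and the salt should separate from ether.

Step 6
Reactants: 10 methyl 3,5-dihydroxybenzoate
Product: 11 methyl 3,5-bis(methoxymethoxy)benzoate
Conditions: MOMCl (2.5 equiv), i-Pr2NEt, CH2Cl2, 0 °C to rt
Reagents that add atoms: chloromethyl methyl ether (MOMCl), COCCl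
Why: Protection of both phenols as MOM acetals by O-alkylation under amine base; the ester is inert.

Step 7
Reactants: 11 methyl 3,5-bis(methoxymethoxy)benzoate
Product: 12 methyl 2,6-dibromo-3,5-bis(methoxymethoxy)benzoate
Conditions: NBS (2.1 equiv), MeCN, 0 °C to rt
Reagents that add atoms: N-bromosuccinimide, O=C1CCC(=O)N1Br
Why: Electrophilic aromatic bromination: C2 and C6 are each ortho to one and para to the other alkoxy group, whereas C4 lies between both acetal groups and is screened, so the 2,6-dibromide should form.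

Step 8
Reactants: 12 methyl 2,6-dibromo-3,5-bis(methoxymethoxy)benzoate; 13 prenylboronic acid pinacol ester
Product: 14 methyl 3,5-bis(methoxymethoxy)-2,6-bis(3-methylbut-2-enyl)benzoate
Conditions: 13 (3 equiv), Pd-PEPPSI-IPent (cat.), aq. KOH, THF, 70 °C
Reagents that add atoms: none
Why: Two-fold Suzuki–Miyaura coupling of an allylic boronate under bulky NHC–palladium conditions known to give the linear product; with a 2,6-disubstituted aryl on palladium the allyl group should couple at its unsubstituted terminus and give 3-methylbut-2-enyl rather than 1,1-dimethylallyl groups, and the doubly ortho-substituted ester resists hydroxide.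

Step 9
Reactants: 14 methyl 3,5-bis(methoxymethoxy)-2,6-bis(3-methylbut-2-enyl)benzoate
Product: 15 [3,5-bis(methoxymethoxy)-2,6-bis(3-methylbut-2-enyl)phenyl]methanol
Conditions: LiAlH4, THF, 0 °C to rt
Reagents that add atoms: none
Why: Hydride reduction of the ester to the benzylic alcohol; LiAlH4 is small enough for the doubly ortho-substituted ester and leaves alkenes and acetals alone.

Step 10
Reactants: 15 [3,5-bis(methoxymethoxy)-2,6-bis(3-methylbut-2-enyl)phenyl]methanol
Product: 16 3-(bromomethyl)-1,5-bis(methoxymethoxy)-2,4-bis(3-methylbut-2-enyl)benzene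
Conditions: CBr4, PPh3, CH2Cl2, 0 °C
Reagents that add atoms: carbon tetrabromide, BrC(Br)(Br)Br
Why: Appel reaction: neutral SN2 conversion of the primary benzylic alcohol into the bromide, which avoids the acid that would cleave MOM groups or start cation–olefin reactions of the prenyl groups.

Step 11
Reactants: 16 3-(bromomethyl)-1,5-bis(methoxymethoxy)-2,4-bis(3-methylbut-2-enyl)benzene
Product: 17 [3,5-bis(methoxymethoxy)-2,6-bis(3-methylbut-2-enyl)benzyl]dimethylsulfonium bromide
Conditions: Me2S (10 equiv), acetone, rt, dark; trituration with Et2O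
Reagents that add atoms: dimethyl sulfide, CSC
Why: SN2 S-alkylation of dimethyl sulfide by the primary benzylic bromide, driven by the excess of sulfide and separation of the salt.

Step 12
Reactants: 9 [2-hydroxy-4,6-bis(methoxymethoxy)-3-(2-methylbut-3-en-2-yl)benzyl]trimethylammonium iodide; 17 [3,5-bis(methoxymethoxy)-2,6-bis(3-methylbut-2-enyl)benzyl]dimethylsulfonium bromide
Product: 21 (±)-2-[3,5-bis(methoxymethoxy)-2,6-bis(3-methylbut-2-enyl)phenyl]-4,6-bis(methoxymethoxy)-7-(2-methylbut-3-en-2-yl)-2,3-dihydro-1-benzofuran, via ortho-quinone methide 18 (not isolated), via benzylic sulfonium ylide 19 (not isolated), via sulfonium phenolate betaine 20 (not isolated)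
Conditions: 17 (1.5 equiv), Cs2CO3 (4 equiv), MeCN–CH2Cl2, 0 °C; 9 in MeCN added slowly; then rt
Reagents that add atoms: none
Why: Carbonate deprotonates the phenol of 9, which loses trimethylamine to the ortho-quinone methide 18, and reversibly deprotonates 17 at the benzylic carbon to ylide 19; the ylide carbon adds to the exocyclic CH2 of 18 (C2–C3 bond, ring A aromatic again) to betaine 20, whose phenoxide displaces dimethyl sulfide at the benzylic carbon (O1–C2 bond). The closest known reaction type is the [4+1] annulation of ortho-quinone methides with sulfonium ylides to 2-substituted 2,3-dihydrobenzofurans, here with the methide released from a phenolic Mannich salt. The furan ring closes by a 5-exo-tet substitution. C2 is formed without control as a racemate, which is acceptable because step 13 turns it into an sp2 carbon. The step needs C-attack of the benzylic ylide on the methide to outrun self-condensation of 18 and reaction through an S-methyl ylide; slow release of 18 into an excess of 19, the unsubstituted methylene terminus and the higher acidity of the benzylic position are expected to secure this, and ring closure can only pass through the one phenoxide oxygen next to the 1,1-dimethylallyl group because the other two ring A oxygens are MOM ethers.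

Step 13
Reactants: 21 (±)-2-[3,5-bis(methoxymethoxy)-2,6-bis(3-methylbut-2-enyl)phenyl]-4,6-bis(methoxymethoxy)-7-(2-methylbut-3-en-2-yl)-2,3-dihydro-1-benzofuran
Product: 22 2-[3,5-bis(methoxymethoxy)-2,6-bis(3-methylbut-2-enyl)phenyl]-4,6-bis(methoxymethoxy)-7-(2-methylbut-3-en-2-yl)-1-benzofuran
Conditions: DDQ (1.1 equiv), 1,4-dioxane, rt to 50 °C
Reagents that add atoms: none
Why: DDQ dehydrogenation: hydride abstraction from C3, benzylic to the three-fold oxygenated ring A, followed by loss of the C2 proton gives the aromatic furan; ring A is the most electron-rich site, so one equivalent at low temperature should act there before the benzylic allylic CH2 groups of ring B.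

Step 14
Reactants: 22 2-[3,5-bis(methoxymethoxy)-2,6-bis(3-methylbut-2-enyl)phenyl]-4,6-bis(methoxymethoxy)-7-(2-methylbut-3-en-2-yl)-1-benzofuran
Product: 23 2-[3,5-dihydroxy-2,6-bis(3-methylbut-2-enyl)phenyl]-7-(2-methylbut-3-en-2-yl)-1-benzofuran-4,6-diol (CNP0115465.0)
Conditions: conc. HCl (cat.), MeOH, 40 °C
Reagents that add atoms: none
Why: Acid-catalysed acetal exchange: in methanol the four MOM groups leave as dimethoxymethane, which keeps formaldehyde away from the nucleophilic rings, and mild acid at moderate temperature should not add the free phenols to the prenyl or 1,1-dimethylallyl double bonds.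

**Compound list**

1 | 2,4,6-trihydroxybenzaldehyde | O=Cc1c(O)cc(O)cc1O | starting material
2 | prenyl bromide (1-bromo-3-methylbut-2-ene) | CC(C)=CCBr | starting material
3 | 2,6-dihydroxy-4-(3-methylbut-2-enyloxy)benzaldehyde | O=Cc1c(O)cc(OCC=C(C)C)cc1O | intermediate
4 | 4-formyl-3,5-dihydroxy-6-(2-methylbut-3-en-2-yl)cyclohexa-2,4-dien-1-one (ortho-dienone, racemic, not isolated) | O=CC1=C(O)C(C(C)(C)C=C)C(=O)C=C1O | intermediate
5 | 2,4,6-trihydroxy-3-(2-methylbut-3-en-2-yl)benzaldehyde | C=CC(C)(C)c1c(O)cc(O)c(C=O)c1O | intermediate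
6 | 2-hydroxy-4,6-bis(methoxymethoxy)-3-(2-methylbut-3-en-2-yl)benzaldehyde | C=CC(C)(C)c1c(OCOC)cc(OCOC)c(C=O)c1O | intermediate
7 | 2-[(dimethyliminio)methyl]-3,5-bis(methoxymethoxy)-6-(2-methylbut-3-en-2-yl)phenolate (iminium phenolate, not isolated) | C=CC(C)(C)c1c(OCOC)cc(OCOC)c(C=[N+](C)C)c1[O-] | intermediate
8 | 2-[(dimethylamino)methyl]-3,5-bis(methoxymethoxy)-6-(2-methylbut-3-en-2-yl)phenol | C=CC(C)(C)c1c(OCOC)cc(OCOC)c(CN(C)C)c1O | intermediate
9 | [2-hydroxy-4,6-bis(methoxymethoxy)-3-(2-methylbut-3-en-2-yl)benzyl]trimethylammonium iodide | C=CC(C)(C)c1c(O)c(C[N+](C)(C)C)c(OCOC)cc1OCOC.[I-] | intermediate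
10 | methyl 3,5-dihydroxybenzoate | COC(=O)c1cc(O)cc(O)c1 | starting material
11 | methyl 3,5-bis(methoxymethoxy)benzoate | COC(=O)c1cc(OCOC)cc(OCOC)c1 | intermediate
12 | methyl 2,6-dibromo-3,5-bis(methoxymethoxy)benzoate | COC(=O)c1c(Br)c(OCOC)cc(OCOC)c1Br | intermediate
13 | prenylboronic acid pinacol ester (4,4,5,5-tetramethyl-2-(3-methylbut-2-enyl)-1,3,2-dioxaborolane) | CC(C)=CCB1OC(C)(C)C(C)(C)O1 | starting material
14 | methyl 3,5-bis(methoxymethoxy)-2,6-bis(3-methylbut-2-enyl)benzoate | COC(=O)c1c(CC=C(C)C)c(OCOC)cc(OCOC)c1CC=C(C)C | intermediate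
15 | [3,5-bis(methoxymethoxy)-2,6-bis(3-methylbut-2-enyl)phenyl]methanol | OCc1c(CC=C(C)C)c(OCOC)cc(OCOC)c1CC=C(C)C | intermediate
16 | 3-(bromomethyl)-1,5-bis(methoxymethoxy)-2,4-bis(3-methylbut-2-enyl)benzene | BrCc1c(CC=C(C)C)c(OCOC)cc(OCOC)c1CC=C(C)C | intermediate
17 | [3,5-bis(methoxymethoxy)-2,6-bis(3-methylbut-2-enyl)benzyl]dimethylsulfonium bromide | C[S+](C)Cc1c(CC=C(C)C)c(OCOC)cc(OCOC)c1CC=C(C)C.[Br-] | intermediate
18 | 3,5-bis(methoxymethoxy)-6-methylidene-2-(2-methylbut-3-en-2-yl)cyclohexa-2,4-dien-1-one (ortho-quinone methide, not isolated) | C=C1C(=O)C(C(C)(C)C=C)=C(OCOC)C=C1OCOC | intermediate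
19 | dimethylsulfonium [3,5-bis(methoxymethoxy)-2,6-bis(3-methylbut-2-enyl)phenyl]methylide (benzylic ylide, not isolated) | C[S+](C)[CH-]c1c(CC=C(C)C)c(OCOC)cc(OCOC)c1CC=C(C)C | intermediate
20 | 2-{2-[3,5-bis(methoxymethoxy)-2,6-bis(3-methylbut-2-enyl)phenyl]-2-(dimethylsulfonio)ethyl}-3,5-bis(methoxymethoxy)-6-(2-methylbut-3-en-2-yl)phenolate (betaine, racemic, not isolated) | C=CC(C)(C)c1c([O-])c(CC([S+](C)C)c2c(CC=C(C)C)c(OCOC)cc(OCOC)c2CC=C(C)C)c(OCOC)cc1OCOC | intermediate
21 | (±)-2-[3,5-bis(methoxymethoxy)-2,6-bis(3-methylbut-2-enyl)phenyl]-4,6-bis(methoxymethoxy)-7-(2-methylbut-3-en-2-yl)-2,3-dihydro-1-benzofuran (racemate at C2, one enantiomer drawn) | C=CC(C)(C)c1c(OCOC)cc(OCOC)c2C[C@H](c3c(CC=C(C)C)c(OCOC)cc(OCOC)c3CC=C(C)C)Oc12 | intermediate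
22 | 2-[3,5-bis(methoxymethoxy)-2,6-bis(3-methylbut-2-enyl)phenyl]-4,6-bis(methoxymethoxy)-7-(2-methylbut-3-en-2-yl)-1-benzofuran | C=CC(C)(C)c1c(OCOC)cc(OCOC)c2cc(-c3c(CC=C(C)C)c(OCOC)cc(OCOC)c3CC=C(C)C)oc12 | intermediate
23 | 2-[3,5-dihydroxy-2,6-bis(3-methylbut-2-enyl)phenyl]-7-(2-methylbut-3-en-2-yl)-1-benzofuran-4,6-diol (achiral) | C=CC(C)(C)c1c(O)cc(O)c2cc(-c3c(CC=C(C)C)c(O)cc(O)c3CC=C(C)C)oc12 | target

**Step count**

Total: 14 steps. Longest linear sequence: 9 steps (10 → 11 → 12 → 14 → 15 → 16 → 17 → 21 → 22 → 23); the ring A branch is 8 steps to the target.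

**Steps most likely to fail**

1. Step 12 (key step). What may go wrong: the betaine may lose dimethyl sulfide by β-elimination to a 2-hydroxystilbene instead of closing at the crowded benzylic carbon, the ylide may form at an S-methyl group, or the methide may oligomerise before the hindered ylide adds.
Fallback (sets out from 9 and 14, comes back at 22, so step 13 is not needed): an intramolecular Wittig synthesis of the benzofuran.
Salt 9 is heated with PPh3 in MeCN, which should exchange trimethylamine for the phosphine and give [2-hydroxy-4,6-bis(methoxymethoxy)-3-(2-methylbut-3-en-2-yl)benzyl]triphenylphosphonium iodide F1.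
Ester 14 is cleaved with KOt-Bu/H2O in THF (anhydrous hydroxide, suited to hindered esters) to 3,5-bis(methoxymethoxy)-2,6-bis(3-methylbut-2-enyl)benzoic acid F2.
F2 is converted under neutral conditions with 1-chloro-N,N,2-trimethylprop-1-en-1-amine into 3,5-bis(methoxymethoxy)-2,6-bis(3-methylbut-2-enyl)benzoyl chloride F3.
F1, F3 and Et3N in toluene should first give the O-aroyl phosphonium salt F4; further Et3N deprotonates it to the phosphorus ylide F5, which on heating attacks the ester carbonyl and forms the C2=C3 bond with O1–C2 already in place, giving 22.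

2. Step 2 (Claisen rearrangement). What may go wrong: the first-formed phenol may react on under the thermal conditions (abnormal Claisen shift through a free ortho hydroxyl, or addition of a hydroxyl to the new vinyl group), or the formyl group may be lost after a second shift to the ipso carbon.
Fallback (sets out from 3, comes back at 5): the rearrangement is moved to a substrate without free hydroxyls.
Both hydroxyls of 3 are masked (NaH, MOMCl, DMF) to give 2,6-bis(methoxymethoxy)-4-(3-methylbut-2-enyloxy)benzaldehyde F6.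
Heating F6 in PhNEt2 should lead through the ortho-dienone F7 to 4-hydroxy-2,6-bis(methoxymethoxy)-3-(2-methylbut-3-en-2-yl)benzaldehyde F8, which has a single free phenol.
Brief treatment of F8 with HCl in MeOH removes both acetals and returns to 5, which enters step 3 unchanged.

3. Step 13 (DDQ dehydrogenation). What may go wrong: hydride abstraction at the benzylic, allylic CH2 groups of the ring B prenyl chains may compete with abstraction at C3 and lead to over-oxidation.
Fallback (sets out from 6 and 17, comes back at 22): the unsaturation is brought in as an oxygen at C3 and removed by dehydration, so no oxidant is needed.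
Aldehyde 6 and salt 17 are treated with KOt-Bu in THF; the ylide 19 adds to the formyl carbon to give the β-hydroxy sulfonium phenolate F9.
The phenoxide of F9 displaces dimethyl sulfide to give 2-[3,5-bis(methoxymethoxy)-2,6-bis(3-methylbut-2-enyl)phenyl]-4,6-bis(methoxymethoxy)-7-(2-methylbut-3-en-2-yl)-2,3-dihydro-1-benzofuran-3-ol F10 (mixture of diastereomers).
Acid-catalysed dehydration of F10 (PPTS cat., toluene, 60 °C), helped by the electron-rich ring A, should give 22.

**Further compounds**

F1 | step 12 | [2-hydroxy-4,6-bis(methoxymethoxy)-3-(2-methylbut-3-en-2-yl)benzyl]triphenylphosphonium iodide | C=CC(C)(C)c1c(O)c(C[P+](c2ccccc2)(c2ccccc2)c2ccccc2)c(OCOC)cc1OCOC.[I-]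
F2 | step 12 | 3,5-bis(methoxymethoxy)-2,6-bis(3-methylbut-2-enyl)benzoic acid | OC(=O)c1c(CC=C(C)C)c(OCOC)cc(OCOC)c1CC=C(C)C
F3 | step 12 | 3,5-bis(methoxymethoxy)-2,6-bis(3-methylbut-2-enyl)benzoyl chloride | ClC(=O)c1c(CC=C(C)C)c(OCOC)cc(OCOC)c1CC=C(C)C
F4 | step 12 | {2-[3,5-bis(methoxymethoxy)-2,6-bis(3-methylbut-2-enyl)benzoyloxy]-4,6-bis(methoxymethoxy)-3-(2-methylbut-3-en-2-yl)benzyl}triphenylphosphonium iodide | C=CC(C)(C)c1c(OC(=O)c2c(CC=C(C)C)c(OCOC)cc(OCOC)c2CC=C(C)C)c(C[P+](c2ccccc2)(c2ccccc2)c2ccccc2)c(OCOC)cc1OCOC.[I-]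
F5 | step 12 | phosphorus ylide of F4 (2-aroyloxybenzylidene-triphenylphosphorane) | C=CC(C)(C)c1c(OC(=O)c2c(CC=C(C)C)c(OCOC)cc(OCOC)c2CC=C(C)C)c(C=P(c2ccccc2)(c2ccccc2)c2ccccc2)c(OCOC)cc1OCOC
F6 | step 2 | 2,6-bis(methoxymethoxy)-4-(3-methylbut-2-enyloxy)benzaldehyde | O=Cc1c(OCOC)cc(OCC=C(C)C)cc1OCOC
F7 | step 2 | 4-formyl-3,5-bis(methoxymethoxy)-6-(2-methylbut-3-en-2-yl)cyclohexa-2,4-dien-1-one (racemic, not isolated) | O=CC1=C(OCOC)C(C(C)(C)C=C)C(=O)C=C1OCOC
F8 | step 2 | 4-hydroxy-2,6-bis(methoxymethoxy)-3-(2-methylbut-3-en-2-yl)benzaldehyde | O=Cc1c(OCOC)c(C(C)(C)C=C)c(O)cc1OCOC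
F9 | step 13 | 2-{2-[3,5-bis(methoxymethoxy)-2,6-bis(3-methylbut-2-enyl)phenyl]-2-(dimethylsulfonio)-1-hydroxyethyl}-3,5-bis(methoxymethoxy)-6-(2-methylbut-3-en-2-yl)phenolate (not isolated) | C=CC(C)(C)c1c([O-])c(C(O)C([S+](C)C)c2c(CC=C(C)C)c(OCOC)cc(OCOC)c2CC=C(C)C)c(OCOC)cc1OCOC
F10 | step 13 | 2-[3,5-bis(methoxymethoxy)-2,6-bis(3-methylbut-2-enyl)phenyl]-4,6-bis(methoxymethoxy)-7-(2-methylbut-3-en-2-yl)-2,3-dihydro-1-benzofuran-3-ol (racemic, mixture of diastereomers) | C=CC(C)(C)c1c(OCOC)cc(OCOC)c2C(O)C(c3c(CC=C(C)C)c(OCOC)cc(OCOC)c3CC=C(C)C)Oc12
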